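## The problem

The target is a 3,3''-biflavanone: two 2-(4-methoxyphenyl)chroman-4-one units joined by a single C3–C3'' bond, with a C2 axis through the middle of that bond. Its four contiguous stereocentres (2S,3R,3''R,2''S) lie on one four-carbon chain. Within each half the 2,3-trans arrangement is the stable one, so C3 can steer C2, but nothing relates C3 to C3'', and the like pairing with its absolute sense must be imposed from outside. C3 and C3'' are α to a ketone and β to the ring oxygen O1, so base can open ring C by β-elimination and erase C2 and C3 together; these centres must be made where they are not acidic, and ring C closed late and gently. The C2–O1 bond is a 4-methoxybenzylic ether and ionises under strong acid. Ring A carries a 5-methoxy group next to the carbonyl and a free 7-hydroxyl, so it has to arrive with its two oxygens already differentiated. The enabling feature is that C2 and C2'' are oxygen-bearing benzylic carbons carrying ring B, each bonded to C3 or C3''; this aryl–CH(O)–C unit is what a [2,3]-Wittig shift of a 4-methoxybenzyl allyl ether produces. Because C3–C3'' can be the central bond of a 1,3-diene flanked by two carbinol ethers, both C2–C3 bonds can form in one C2-symmetric operation.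

## Retrosynthesis

**17 from 16 (O7–Si and O7''–Si).** The two 7-hydroxyls are carried as triisopropylsilyl ethers to the end. The cut removes no skeletal complexity, but it lets ring A enter as a single regiodefined organolithium. The forward step must be a buffered desilylation that leaves ring C closed.

**16 from 15 (O1–C8a and O1''–C8a'').** Ring C is opened at the aryl–oxygen bond. Cutting O1–C2 instead would make C2 the last stereocentre formed and would pass through a chalcone or an easily ionised benzylic carbinol. With the aryl–oxygen cut, the C2 oxygen is an ordinary carbinol oxygen and C2 keeps its configuration on closure. Precursor 15 is acyclic, with two β-hydroxy ketones each facing an ortho-fluorine. The forward reaction is a twofold six-membered nucleophilic aromatic substitution that must outrun retro-aldol cleavage.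

**15 from 10 and 13 (C4–C4a and C4''–C4a''); 13 from 12, 12 from 11.** Both A rings are removed as two molecules of aryllithium 13. The acyl partner is the cis-fused dilactone 10, in which C3 and C3'' are ring-fusion carbons and cannot epimerise singly. A lactone stops at the ketone oxidation level after one addition, and opening the two lactones frees exactly the two C2 hydroxyls needed next. A Friedel–Crafts acylation would have to choose between two similar ring positions under acid. Lithiation of 12, made from 11, is directed to the one carbon between fluorine and methoxy.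

**10 from 9, 9 from 7 through 8 (the propenyl C=C bonds).** The lactone carbonyl carbons C4 and C4'' are traced back through lactols to aldehydes and then to the inner carbons of two propenyl groups. The propenyl groups are what the sigmatropic step leaves behind, so no separate carbonyl installation is needed. The forward steps require ozone to cleave the alkenes without attacking the anisyl rings, and each aldehyde of 8 to be trapped at once as a five-membered lactol.

**7 from 5 through 6 (C2–C3 and C2''–C3'').** This is the strategic cut. A cut at C3–C3'' would be a dimerisation with no handle on the like/unlike pairing. An aldol-type reading of C2–C3 would need a double anti-aldol of a succinate with absolute control. The [2,3]-shift instead moves stereochemical information from two easily made carbinol carbons onto C3 and C3'' and sets C2 and C2'' through alkene geometry. Precursor 5 has two stereocentres and no carbon–carbon bond to an aromatic ring. The forward reaction has to lithiate both benzylic positions, rearrange twice and transfer chirality cleanly.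

**5 from 3 and 4; 3 from 2; 2 from 1.** The two benzyl–oxygen bonds are made by etherification of dienediol 3 with two molecules of chloride 4. The E,E-diene comes from diynediol 2 by alkyne reduction. The central bond of 2 comes from oxidative coupling of two molecules of 1, so both stereocentres of 5 are purchased.

## Roads not taken

**Alternative 1:** The cut is C3–C3'' together with both O1–C2 bonds, back to chalcone A1. In the forward key step Ag2O would oxidise the 4-hydroxyl of A1 to a phenoxyl radical with spin density at the enone α-carbon. Two radicals would join there, and each 2'-hydroxyl would add to its quinone-methide carbon under a chiral BINOL-derived phosphoric acid to give A2. O-Methylation of the two new phenols and hydrogenolysis of benzyl and bromine would finish the synthesis.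
- Merits: the skeleton and both C rings form in one biomimetic operation from an achiral monomer. In step count this road is clearly shorter than the chosen one.
- Weak points: the C3–C3'' bond forms in a radical–radical combination that the acid catalyst does not control. The like/unlike pairing and the absolute configuration at C3 and C3'' are therefore left to chance, and the catalyst can only bias the later closure at C2. An enone-conjugated phenoxyl radical carries little spin at the α-carbon, and a 2'-hydroxychalcone has its own oxidative cyclisation pathways.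
- Comparison: the chosen plan is longer, but each of the four stereocentres has an identifiable control element.

**Alternative 2:** The cut is C4–C4a and C4''–C4a'': dilactone A3 (identical with 10) is opened by aryllithium A4 (identical with 13) to give A5 (identical with 15). This is the bond construction used in step 8 of the chosen route, so the two plans are equal on that point.
- Merits: a convergent union of three pieces through a rigid, C2-symmetric electrophile whose ring-fusion carbons cannot epimerise. If A3 could be had in two or three steps, this road would be shorter than the chosen one.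
- Weak points: as a strategy it leaves the origin of A3 open. The usual entries to such dilactones (oxidative dimerisation of a cinnamic acid, double aldol of a succinate) would be expected to favour the less crowded exo,exo-diaryl isomer. That isomer maps onto 2,3-cis flavanone units, and the first entry gives racemic material. The target needs the enantiopure endo,endo isomer.
- Comparison: the chosen plan supplies exactly that isomer, with C3/C3'' fixed by chirality transfer and C2/C2'' by alkene geometry. The price is six steps before the acylation.

**Alternative 3:** The cut removes both A rings at C8–C8a and C5–C4a, back to bis(bromodihydropyranone) A6 and diene A7. In the forward key step the nucleophilic CH2 terminus of A7 would bond to the β-carbon (C8a) of each bromo-enone and the ketene-acetal carbon to C4a. Loss of HBr and methanol would aromatise both rings to A8, whose silyl groups fall off on work-up.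
- Merits: ring A is built with the 5-methoxy/7-hydroxy pattern fixed by the diene. No aryllithium and no late base-mediated ring closure are needed. In this respect its endgame is cleaner than the chosen one.
- Weak points: A6 already contains the C3–C3'' bond and all four stereocentres, so the central problem is passed on unsolved. A6 is a push–pull alkene and a poor dienophile. The forcing conditions it would need threaten C3 and C3'', which are α to a ketone and β to the ring oxygen.
- Comparison: the chosen plan accepts a more delicate ring-C closure in return for a defined origin of the stereocentres.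

Key step: step 4

Remark: 15 is drawn as the open hydroxy ketone; its ring–chain tautomer is the protonated form of 14, and either form enters step 9.
Remark: in the twofold steps the half-reacted species is numbered only in step 4, where the second event meets a different type of allyl ether.
Remark: steps 1, 3 and 8 each build two molecules of one compound into the product; the second molecule is entered under "Reagents that add atoms".

## Steps

Step 1
Reactants: 1 (R)-but-3-yn-2-ol (two molecules)
Product: 2 (2R,7R)-octa-3,5-diyne-2,7-diol
Conditions: CuCl (cat.), TMEDA, O2 (balloon), acetone, rt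
Reagents that add atoms: (R)-but-3-yn-2-ol (second molecule of 1), C[C@@H](O)C#C
Why: Glaser–Hay oxidative homocoupling joins the terminal alkynyl carbons of two molecules of 1; the carbinol stereocentres are remote from the reacting carbon and are untouched.

Step 2
Reactants: 2 (2R,7R)-octa-3,5-diyne-2,7-diol
Product: 3 (2R,3E,5E,7R)-octa-3,5-diene-2,7-diol
Conditions: LiAlH4, THF, 0 °C → reflux; then H2O, aq. NaOH
Reagents that add atoms: none
Why: Hydroxyl-directed trans-hydroalumination of propargylic alcohols: each aluminium alkoxide delivers hydride intramolecularly and protonolysis of the vinylalane gives an E alkene, so the diynediol should give the E,E-diene with both carbinol centres unchanged.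

Step 3
Reactants: 3 (2R,3E,5E,7R)-octa-3,5-diene-2,7-diol; 4 4-methoxybenzyl chloride (two molecules)
Product: 5 (2R,3E,5E,7R)-2,7-bis[(4-methoxybenzyl)oxy]octa-3,5-diene
Conditions: NaH (2.5 equiv), 4 (2.4 equiv), Bu4NI (cat.), THF/DMF, 0 °C → rt
Reagents that add atoms: 4-methoxybenzyl chloride (second molecule of 4), COc1ccc(CCl)cc1
Why: Twofold Williamson ether synthesis (SN2 at the benzylic chloride, iodide catalysis), one molecule of 4 per hydroxyl; the carbinol C–O bonds are not broken, so both R centres are retained.

Step 4
Reactants: 5 (2R,3E,5E,7R)-2,7-bis[(4-methoxybenzyl)oxy]octa-3,5-diene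
Product: 7 (1S,2R,3R,4S)-1,4-bis(4-methoxyphenyl)-2,3-di[(E)-prop-1-enyl]butane-1,4-diol, via mono-rearranged lithium alkoxide 6 (not isolated)
Conditions: n-BuLi (excess), THF, −78 °C; then aq. NH4Cl
Reagents that add atoms: none
Why: n-BuLi removes one benzylic proton of each 4-methoxybenzyl ether, and each α-oxybenzyllithium undergoes a concerted six-electron [2,3]-Wittig shift through a five-membered envelope, bonding the benzylic carbon to the inner diene carbon (C4, then C5 of the octadiene) while the C–O bond at C2 (then C7) breaks and the double bond moves outward as an E-propenyl group. The closest known reaction type is the [2,3]-Wittig rearrangement of secondary (E)-allyl benzyl ethers with 1,3-transfer of chirality; here it runs twice, first on the dienyl ether to give alkoxide 6, then on the isolated allyl ether that remains in 6. No ring is closed. The two inner stereocentres (future C3 and C3'') are set by the (R)-carbinol carbons: with the methyl group pseudo-equatorial the oxygen lies on one alkene face and delivers the carbanion to that same face, which gives the R configuration at both carbons and the E geometry of the new double bond. The two carbinol stereocentres (future C2 and C2'') are set by the E geometry of the reacting double bonds together with the exo position of the 4-methoxyphenyl group in the envelope, which gives the anti relationship (S next to R) of a trans-flavanone. The step needs [2,3]- over [1,2]- and [1,4]-shift, secured by holding the anions at −78 °C where the radical-pair pathways are slow. It also needs benzylic over dienylic lithiation, which the unhindered CH2 group next to oxygen should favour over the methyl-substituted allylic C–H.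

Step 5
Reactants: 7 (1S,2R,3R,4S)-1,4-bis(4-methoxyphenyl)-2,3-di[(E)-prop-1-enyl]butane-1,4-diol
Product: 9 (1R,4S,5R,8S)-4,8-bis(4-methoxyphenyl)-3,7-dioxabicyclo[3.3.0]octane-2,6-diol (bis-lactol; mixture of anomers), via dialdehyde 8 (not isolated)
Conditions: O3, CH2Cl2/MeOH, −78 °C (Sudan Red 7B end point); then Me2S, −78 °C → rt
Reagents that add atoms: ozone, [O-][O+]=O
Why: Ozonolysis with reductive work-up cleaves the two disubstituted alkenes much faster than ozone attacks the anisyl rings; each aldehyde of 8 has a γ-hydroxyl and should close to a five-membered lactol, which takes the β-hydroxy aldehydes out of retro-aldol and epimerisation equilibria. The like (R,R) configuration of the two central carbons corresponds to the cis-fused bicycle, so no stereocentre is changed.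

Step 6
Reactants: 9 (1R,4S,5R,8S)-4,8-bis(4-methoxyphenyl)-3,7-dioxabicyclo[3.3.0]octane-2,6-diol
Product: 10 (1R,4S,5R,8S)-4,8-bis(4-methoxyphenyl)-3,7-dioxabicyclo[3.3.0]octane-2,6-dione (cis-fused; both aryl groups on the concave face)
Conditions: TEMPO (cat.), PhI(OAc)2, CH2Cl2, rt
Reagents that add atoms: none
Why: Oxoammonium-mediated oxidation of lactols to lactones under nearly neutral conditions; the acid-sensitive 4-methoxybenzylic C–O bonds and the ring-fusion carbons are not disturbed.

Step 7
Reactants: 11 3-fluoro-5-methoxyphenol
Product: 12 (3-fluoro-5-methoxyphenoxy)triisopropylsilane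
Conditions: TIPSCl, imidazole, DMF, rt
Reagents that add atoms: triisopropylsilyl chloride, CC(C)[Si](Cl)(C(C)C)C(C)C
Why: Standard silylation of a phenol; the bulky silyl group withstands n-BuLi and shields both ring positions next to it in the following lithiation.

Step 8
Reactants: 12 (3-fluoro-5-methoxyphenoxy)triisopropylsilane (two molecules); 10 (1R,4S,5R,8S)-4,8-bis(4-methoxyphenyl)-3,7-dioxabicyclo[3.3.0]octane-2,6-dione
Product: 15 (1S,2R,3R,4S)-2,3-bis[2-fluoro-6-methoxy-4-(triisopropylsilyloxy)benzoyl]-1,4-bis(4-methoxyphenyl)butane-1,4-diol, via aryllithium 13 (not isolated), via dilithium bis-hemiketal alkoxide 14 (not isolated)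
Conditions: 12 (2.2 equiv), n-BuLi (2.2 equiv), THF, −78 °C; then 10 in THF, −78 °C; aq. NH4Cl at −78 °C
Reagents that add atoms: (3-fluoro-5-methoxyphenoxy)triisopropylsilane (second molecule of 12), COc1cc(F)cc(O[Si](C(C)C)(C(C)C)C(C)C)c1
Why: Directed ortho-lithiation of 12 occurs at the one carbon flanked by fluorine and methoxy and gives 13, which is kept at −78 °C to avoid loss of LiF. Nucleophilic acyl addition of one molecule of 13 to each lactone carbonyl gives the tetrahedral adduct 14, which does not collapse at this temperature, so each carbonyl takes up one aryl group only; protonation and ring opening give 15 without touching the four stereocentres.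

Step 9
Reactants: 15 (1S,2R,3R,4S)-2,3-bis[2-fluoro-6-methoxy-4-(triisopropylsilyloxy)benzoyl]-1,4-bis(4-methoxyphenyl)butane-1,4-diol
Product: 16 (2S,3R,2''S,3''R)-5,5''-dimethoxy-2,2''-bis(4-methoxyphenyl)-7,7''-bis(triisopropylsilyloxy)-[3,3''-bichroman]-4,4''-dione
Conditions: NaH, THF, 0 °C → rt
Reagents that add atoms: none
Why: Twofold intramolecular nucleophilic aromatic substitution: each benzylic alkoxide attacks the fluorine-bearing carbon ortho to its own ketone (six-membered closure preferred over the seven-membered alternative) through a Meisenheimer intermediate stabilised by the carbonyl group. The carbinol C–O bonds are not broken, so C2 and C2'' are retained; NaF precipitates from THF and cannot cleave the aryl silyl ethers before ring closure.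

Step 10
Reactants: 16 (2S,3R,2''S,3''R)-5,5''-dimethoxy-2,2''-bis(4-methoxyphenyl)-7,7''-bis(triisopropylsilyloxy)-[3,3''-bichroman]-4,4''-dione
Product: 17 4',4''',5,5''-tetramethylchamaejasmin, (2S,3R,2''S,3''R)-7,7''-dihydroxy-5,5''-dimethoxy-2,2''-bis(4-methoxyphenyl)-[3,3''-bichroman]-4,4''-dione
Conditions: TBAF, AcOH, THF, 0 °C
Reagents that add atoms: none
Why: Fluoride cleavage of aryl silyl ethers, which are activated by the para carbonyl; the acetic acid buffer keeps the medium from opening ring C by β-elimination at C3 or C3''.

## Compound list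

1 | (R)-but-3-yn-2-ol | C[C@@H](O)C#C | starting material
2 | (2R,7R)-octa-3,5-diyne-2,7-diol | C[C@@H](O)C#CC#C[C@@H](C)O | intermediate
3 | (2R,3E,5E,7R)-octa-3,5-diene-2,7-diol | C[C@@H](O)/C=C/C=C/[C@@H](C)O | intermediate
4 | 4-methoxybenzyl chloride | COc1ccc(CCl)cc1 | starting material
5 | (2R,3E,5E,7R)-2,7-bis[(4-methoxybenzyl)oxy]octa-3,5-diene | C[C@@H](OCc1ccc(OC)cc1)/C=C/C=C/[C@@H](C)OCc1ccc(OC)cc1 | intermediate
6 | lithium (1S,2R,3E,5R)-5-[(4-methoxybenzyl)oxy]-1-(4-methoxyphenyl)-2-[(E)-prop-1-enyl]hex-3-en-1-olate (not isolated) | COc1ccc([C@@H]([O-])[C@H](/C=C/C)/C=C/[C@@H](C)OCc2ccc(OC)cc2)cc1.[Li+] | intermediate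
7 | (1S,2R,3R,4S)-1,4-bis(4-methoxyphenyl)-2,3-di[(E)-prop-1-enyl]butane-1,4-diol | COc1ccc([C@@H](O)[C@H](/C=C/C)[C@@H](/C=C/C)[C@H](O)c2ccc(OC)cc2)cc1 | intermediate
8 | (2R,3R)-2,3-bis[(S)-hydroxy(4-methoxyphenyl)methyl]butanedial (not isolated) | COc1ccc([C@@H](O)[C@H](C=O)[C@@H](C=O)[C@H](O)c2ccc(OC)cc2)cc1 | intermediate
9 | (1R,4S,5R,8S)-4,8-bis(4-methoxyphenyl)-3,7-dioxabicyclo[3.3.0]octane-2,6-diol, mixture of anomers at C2 and C6 | COc1ccc([C@H]2OC(O)[C@@H]3[C@H]2C(O)O[C@@H]3c2ccc(OC)cc2)cc1 | intermediate
10 | (1R,4S,5R,8S)-4,8-bis(4-methoxyphenyl)-3,7-dioxabicyclo[3.3.0]octane-2,6-dione | COc1ccc([C@H]2OC(=O)[C@@H]3[C@H]2C(=O)O[C@@H]3c2ccc(OC)cc2)cc1 | intermediate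
11 | 3-fluoro-5-methoxyphenol | COc1cc(O)cc(F)c1 | starting material
12 | (3-fluoro-5-methoxyphenoxy)triisopropylsilane | COc1cc(F)cc(O[Si](C(C)C)(C(C)C)C(C)C)c1 | intermediate
13 | [2-fluoro-6-methoxy-4-(triisopropylsilyloxy)phenyl]lithium (not isolated) | COc1cc(O[Si](C(C)C)(C(C)C)C(C)C)cc(F)c1[Li] | intermediate
14 | dilithium (1R,4S,5R,8S)-2,6-bis[2-fluoro-6-methoxy-4-(triisopropylsilyloxy)phenyl]-4,8-bis(4-methoxyphenyl)-3,7-dioxabicyclo[3.3.0]octane-2,6-bis(olate), configuration at C2 and C6 not defined (not isolated) | COc1ccc([C@H]2OC([O-])(c4c(F)cc(O[Si](C(C)C)(C(C)C)C(C)C)cc4OC)[C@@H]3[C@H]2C([O-])(c2c(F)cc(O[Si](C(C)C)(C(C)C)C(C)C)cc2OC)O[C@@H]3c2ccc(OC)cc2)cc1.[Li+].[Li+] | intermediate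
15 | (1S,2R,3R,4S)-2,3-bis[2-fluoro-6-methoxy-4-(triisopropylsilyloxy)benzoyl]-1,4-bis(4-methoxyphenyl)butane-1,4-diol | COc1ccc([C@@H](O)[C@H](C(=O)c2c(F)cc(O[Si](C(C)C)(C(C)C)C(C)C)cc2OC)[C@@H](C(=O)c2c(F)cc(O[Si](C(C)C)(C(C)C)C(C)C)cc2OC)[C@H](O)c2ccc(OC)cc2)cc1 | intermediate
16 | (2S,3R,2''S,3''R)-5,5''-dimethoxy-2,2''-bis(4-methoxyphenyl)-7,7''-bis(triisopropylsilyloxy)-[3,3''-bichroman]-4,4''-dione | COc1ccc([C@H]2Oc3cc(O[Si](C(C)C)(C(C)C)C(C)C)cc(OC)c3C(=O)[C@@H]2[C@H]2C(=O)c3c(OC)cc(O[Si](C(C)C)(C(C)C)C(C)C)cc3O[C@@H]2c2ccc(OC)cc2)cc1 | intermediate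
17 | 4',4''',5,5''-tetramethylchamaejasmin, (2S,3R,2''S,3''R)-7,7''-dihydroxy-5,5''-dimethoxy-2,2''-bis(4-methoxyphenyl)-[3,3''-bichroman]-4,4''-dione | COc1ccc([C@H]2Oc3cc(O)cc(OC)c3C(=O)[C@@H]2[C@H]2C(=O)c3c(OC)cc(O)cc3O[C@@H]2c2ccc(OC)cc2)cc1 | target

## Step count and least certain steps

Total: 10 steps. Longest linear sequence: 9 steps (steps 1–6 and 8–10); step 7 is a one-step branch.

**Step 4 (key step).** Three processes may erode it. Lithiation may be incomplete or misdirected, because the 4-methoxy group lowers the benzylic acidity and the dienylic C–H next to oxygen competes. The anti preference at the carbinol carbons may be only moderate, since an exo aryl group in an E substrate is not strongly favoured, and any erosion is compounded over two events. Warming to force the second lithiation on an alkoxide may let the [1,2]-shift leak in.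

Fallback: run the two shifts as separate single rearrangements, setting out from 5 and returning at 7. Treating 5 with a limited amount of n-BuLi at −78 °C should give the mono-rearranged alcohol F1 (unreacted 5 is recycled). Silylation with Et3SiCl and imidazole gives the triethylsilyl ether F2. A second [2,3]-Wittig shift then runs on this neutral, protected allyl ether to give the mono-silyl ether of the diol F3, and TBAF releases 7. Each event then runs on a monoanion, and the minor carbinol epimer can be removed after each shift.

**Step 8.** The hindered, basic aryllithium may enolise a lactone instead of adding. β-Elimination of the neighbouring acyloxy group would then open the bicycle. If warming is needed, 13 may lose LiF to an aryne, and the second addition may stall.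

Fallback: move the addition to the aldehyde oxidation level, setting out from 7 and returning at 15. Et3SiCl and imidazole give the bis(triethylsilyl) ether F4. Ozonolysis with Me2S work-up gives the bis(silyloxy) dialdehyde F5. Addition of 13 at −78 °C with a cold quench gives the bis-carbinol F6 as a mixture of epimers at the new carbinols. Dess–Martin periodinane oxidises it to the diketone F7. HF·pyridine then removes the alkyl silyl ethers, leaving the aryl silyl ethers, to give 15.

**Step 9.** The β-alkoxide may fragment by retro-aldol cleavage to an aromatic aldehyde and an enolate before it substitutes. The carbon α to the ketone may epimerise. Excess base may open the finished ring C by β-elimination. Loss of a silyl group before closure would deactivate the arene.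

Fallback: close the other bond of the ring oxygen (O1–C2) under acid instead of base, setting out from 10 and returning at 16. Commercial 5-methoxybenzene-1,3-diol is mono-silylated to 3-methoxy-5-(triisopropylsilyloxy)phenol F8, and protection with MOMCl and i-Pr2NEt gives the methoxymethyl ether F9. Lithiation with n-BuLi between the methoxy and methoxymethoxy groups gives aryllithium F10, and addition of two equivalents of it to 10 at −78 °C gives the bis(aryl ketone) diol F11. HCl in MeOH removes the methoxymethyl groups to give the bis(2-hydroxyaryl ketone) F12. The same acid should ionise each 4-methoxybenzylic carbinol, and the phenol should trap the cation in a six-membered closure, anti to the C3 substituent, to give 16. This path puts C2 and C2'' under the control of C3 and C3'' and would also tolerate imperfect anti selectivity in step 4. Its own hazard is loss of a proton from C3 at the cation stage.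

**Step 5.** Excess ozone may oxidise the electron-rich anisyl rings. The β-hydroxy aldehydes of 8 may fragment or epimerise before the lactols close.

Fallback: two-stage cleavage, setting out from 7 and returning at 9. Dihydroxylation with OsO4 (cat.) and N-methylmorpholine N-oxide gives the hexaol F13 as a mixture at the new carbinols. NaIO4 in aqueous THF then cleaves both glycols, and the dialdehyde closes to 9.

## Further compounds

F1 | step 4 | (1S,2R,3E,5R)-5-[(4-methoxybenzyl)oxy]-1-(4-methoxyphenyl)-2-[(E)-prop-1-enyl]hex-3-en-1-ol | COc1ccc([C@@H](O)[C@H](/C=C/C)/C=C/[C@@H](C)OCc2ccc(OC)cc2)cc1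
F2 | step 4 | triethylsilyl ether of F1 | COc1ccc([C@@H](O[Si](CC)(CC)CC)[C@H](/C=C/C)/C=C/[C@@H](C)OCc2ccc(OC)cc2)cc1
F3 | step 4 | mono(triethylsilyl) ether of 7 | COc1ccc([C@@H](O[Si](CC)(CC)CC)[C@H](/C=C/C)[C@@H](/C=C/C)[C@H](O)c2ccc(OC)cc2)cc1
F4 | step 8 | bis(triethylsilyl) ether of 7 | COc1ccc([C@@H](O[Si](CC)(CC)CC)[C@H](/C=C/C)[C@@H](/C=C/C)[C@H](O[Si](CC)(CC)CC)c2ccc(OC)cc2)cc1
F5 | step 8 | (2R,3R)-2,3-bis[(S)-(4-methoxyphenyl)(triethylsilyloxy)methyl]butanedial | COc1ccc([C@@H](O[Si](CC)(CC)CC)[C@H](C=O)[C@@H](C=O)[C@H](O[Si](CC)(CC)CC)c2ccc(OC)cc2)cc1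
F6 | step 8 | 2,3-bis{[2-fluoro-6-methoxy-4-(triisopropylsilyloxy)phenyl](hydroxy)methyl}-1,4-bis(4-methoxyphenyl)-1,4-bis(triethylsilyloxy)butane, mixture of epimers at the new carbinols | COc1ccc([C@@H](O[Si](CC)(CC)CC)[C@H](C(O)c2c(F)cc(O[Si](C(C)C)(C(C)C)C(C)C)cc2OC)[C@@H](C(O)c2c(F)cc(O[Si](C(C)C)(C(C)C)C(C)C)cc2OC)[C@H](O[Si](CC)(CC)CC)c2ccc(OC)cc2)cc1
F7 | step 8 | bis(triethylsilyl) ether of 15 | COc1ccc([C@@H](O[Si](CC)(CC)CC)[C@H](C(=O)c2c(F)cc(O[Si](C(C)C)(C(C)C)C(C)C)cc2OC)[C@@H](C(=O)c2c(F)cc(O[Si](C(C)C)(C(C)C)C(C)C)cc2OC)[C@H](O[Si](CC)(CC)CC)c2ccc(OC)cc2)cc1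
F8 | step 9 | 3-methoxy-5-(triisopropylsilyloxy)phenol | COc1cc(O)cc(O[Si](C(C)C)(C(C)C)C(C)C)c1
F9 | step 9 | 1-methoxy-3-(methoxymethoxy)-5-(triisopropylsilyloxy)benzene | COCOc1cc(OC)cc(O[Si](C(C)C)(C(C)C)C(C)C)c1
F10 | step 9 | [2-methoxy-6-(methoxymethoxy)-4-(triisopropylsilyloxy)phenyl]lithium | COCOc1cc(O[Si](C(C)C)(C(C)C)C(C)C)cc(OC)c1[Li]
F11 | step 9 | (1S,2R,3R,4S)-2,3-bis[2-methoxy-6-(methoxymethoxy)-4-(triisopropylsilyloxy)benzoyl]-1,4-bis(4-methoxyphenyl)butane-1,4-diol | COc1ccc([C@@H](O)[C@H](C(=O)c2c(OCOC)cc(O[Si](C(C)C)(C(C)C)C(C)C)cc2OC)[C@@H](C(=O)c2c(OCOC)cc(O[Si](C(C)C)(C(C)C)C(C)C)cc2OC)[C@H](O)c2ccc(OC)cc2)cc1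
F12 | step 9 | (1S,2R,3R,4S)-2,3-bis[2-hydroxy-6-methoxy-4-(triisopropylsilyloxy)benzoyl]-1,4-bis(4-methoxyphenyl)butane-1,4-diol | COc1ccc([C@@H](O)[C@H](C(=O)c2c(O)cc(O[Si](C(C)C)(C(C)C)C(C)C)cc2OC)[C@@H](C(=O)c2c(O)cc(O[Si](C(C)C)(C(C)C)C(C)C)cc2OC)[C@H](O)c2ccc(OC)cc2)cc1
F13 | step 5 | (1S,2R,3R,4S)-2,3-bis(1,2-dihydroxypropyl)-1,4-bis(4-methoxyphenyl)butane-1,4-diol, mixture at the new carbinols | COc1ccc([C@@H](O)[C@H](C(O)C(C)O)[C@@H](C(O)C(C)O)[C@H](O)c2ccc(OC)cc2)cc1
A1 | alternative 1 | (E)-1-[4-(benzyloxy)-2-hydroxy-6-methoxyphenyl]-3-(3,5-dibromo-4-hydroxyphenyl)prop-2-en-1-one | O=C(/C=C/c1cc(Br)c(O)c(Br)c1)c1c(O)cc(OCc2ccccc2)cc1OC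
A2 | alternative 1 | 7,7''-di-O-benzyl-3',5',3''',5'''-tetrabromo-4',4'''-di-O-demethyl derivative of 17 | Oc1c(Br)cc([C@H]2Oc3cc(OCc4ccccc4)cc(OC)c3C(=O)[C@@H]2[C@H]2C(=O)c3c(OC)cc(OCc4ccccc4)cc3O[C@@H]2c2cc(Br)c(O)c(Br)c2)cc1Br
A3 | alternative 2 | (1R,4S,5R,8S)-4,8-bis(4-methoxyphenyl)-3,7-dioxabicyclo[3.3.0]octane-2,6-dione (identical with 10) | COc1ccc([C@H]2OC(=O)[C@@H]3[C@H]2C(=O)O[C@@H]3c2ccc(OC)cc2)cc1
A4 | alternative 2 | [2-fluoro-6-methoxy-4-(triisopropylsilyloxy)phenyl]lithium (identical with 13) | COc1cc(O[Si](C(C)C)(C(C)C)C(C)C)cc(F)c1[Li]
A5 | alternative 2 | (1S,2R,3R,4S)-2,3-bis[2-fluoro-6-methoxy-4-(triisopropylsilyloxy)benzoyl]-1,4-bis(4-methoxyphenyl)butane-1,4-diol (identical with 15) | COc1ccc([C@@H](O)[C@H](C(=O)c2c(F)cc(O[Si](C(C)C)(C(C)C)C(C)C)cc2OC)[C@@H](C(=O)c2c(F)cc(O[Si](C(C)C)(C(C)C)C(C)C)cc2OC)[C@H](O)c2ccc(OC)cc2)cc1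
A6 | alternative 3 | (2S,3R,2'S,3'R)-5,5'-dibromo-2,2'-bis(4-methoxyphenyl)-2,2',3,3'-tetrahydro-[3,3'-bi-4H-pyran]-4,4'-dione | COc1ccc([C@H]2OC=C(Br)C(=O)[C@@H]2[C@H]2C(=O)C(Br)=CO[C@@H]2c2ccc(OC)cc2)cc1
A7 | alternative 3 | 1,1-dimethoxy-3-(trimethylsilyloxy)buta-1,3-diene | COC(OC)=CC(=C)O[Si](C)(C)C
A8 | alternative 3 | 7,7''-bis(trimethylsilyl) ether of 17 | COc1ccc([C@H]2Oc3cc(O[Si](C)(C)C)cc(OC)c3C(=O)[C@@H]2[C@H]2C(=O)c3c(OC)cc(O[Si](C)(C)C)cc3O[C@@H]2c2ccc(OC)cc2)cc1
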